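**Plan**

- Retrosynthesis: the seven allyl groups are removed first. The E C=C of the caffeoyl unit is then cut, that is the bond between the α-carbon of the ester carbonyl and the benzylic carbon on ring A (the central arene bearing the enol ether oxygen). Because that carbon sits on an arene, the electrophile is an aldehyde without α-hydrogen and the partner is a malonic half ester already bound to the (R)-lactate oxygen.
- The ring A aldehyde is cut further at the enol ether C=C (aldol condensation of a ring A aryloxyacetate with the ring B aldehyde) and at the ring A O–CH2 bond. The half ester is cut at the malonyl C–O bond (Meldrum's acid plus allylated danshensu, ring C).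
- Forward: no ring is formed. Ring A is joined to ring B (O-alkylation, aldol addition, dehydration), the lactate fragment is malonylated separately, the halves are united by decarboxylative olefination, and the allyl groups are removed last.
- Stereochemistry: the R centre is bought with (R)-danshensu and never touched. The Z enol ether comes from a thermodynamically controlled E1cB elimination. The E caffeoyl alkene comes from the decarboxylative elimination.

Key step: step 10

Assumption: (R)-danshensu is purchased as the enantiopure free acid (from its sodium salt one equivalent less base is needed in step 8); allyl bromoacetate and Meldrum's acid are bought.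

**Route**

Step 1
Reactants: 1 3,4-dihydroxybenzaldehyde; 2 allyl bromide
Product: 3 4-(allyloxy)-3-hydroxybenzaldehyde
Conditions: allyl bromide (1.1 equiv), NaHCO3 (1.5 equiv), DMF, 40 °C
Reagents that add atoms: allyl bromide (2), C=CCBr
Why: The 4-OH is conjugated with the para formyl group and is the more acidic phenol, so the weak base ionises it selectively and the Williamson etherification should stop at the 4-O-allyl ether.

Step 2
Reactants: 1 3,4-dihydroxybenzaldehyde; 2 allyl bromide
Product: 4 3,4-bis(allyloxy)benzaldehyde (ring B aldehyde)
Conditions: allyl bromide (2.5 equiv), K2CO3 (3 equiv), DMF, 60 °C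
Reagents that add atoms: allyl bromide (2), C=CCBr
Why: With excess carbonate and halide both phenols undergo Williamson etherification while the aldehyde is inert.

Step 3
Reactants: 3 4-(allyloxy)-3-hydroxybenzaldehyde
Product: 5 2-(allyloxy)-5-(dimethoxymethyl)phenol
Conditions: HC(OMe)3, p-TsOH·H2O (cat.), MeOH, rt; Et3N quench
Reagents that add atoms: trimethyl orthoformate, COC(OC)OC; methanol, CO
Why: Acid-catalysed acetalisation with the orthoformate as water scavenger masks the ring A formyl group so that it cannot compete as an electrophile in step 5; the base quench protects the labile acetal on isolation.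

Step 4
Reactants: 5 2-(allyloxy)-5-(dimethoxymethyl)phenol; 6 allyl bromoacetate
Product: 7 allyl 2-[2-(allyloxy)-5-(dimethoxymethyl)phenoxy]acetate
Conditions: allyl bromoacetate (1.1 equiv), K2CO3, acetone, rt to 50 °C
Reagents that add atoms: allyl bromoacetate (6), C=CCOC(=O)CBr
Why: Williamson O-alkylation (SN2) of the phenoxide with the reactive α-bromo ester proceeds under mild carbonate conditions that leave the acetal and the allyl ester intact.

Step 5
Reactants: 7 allyl 2-[2-(allyloxy)-5-(dimethoxymethyl)phenoxy]acetate; 4 3,4-bis(allyloxy)benzaldehyde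
Product: 9 allyl 3-[3,4-bis(allyloxy)phenyl]-2-[2-(allyloxy)-5-(dimethoxymethyl)phenoxy]-3-hydroxypropanoate (racemic diastereomer mixture), via lithium enolate 8 (not isolated)
Conditions: LiN(i-Pr)2 (1.05 equiv), THF, –78 °C; then 4, –78 °C; AcOH quench at –78 °C
Reagents that add atoms: none
Why: Directed aldol addition of the preformed lithium ester enolate to a non-enolisable aldehyde at –78 °C, where ester-enolate Claisen rearrangement of the allyl ester and self-condensation should be negligible; the two new stereocentres form without control and are both erased in step 6.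

Step 6
Reactants: 9 aldol adduct
Product: 11 allyl (Z)-3-[3,4-bis(allyloxy)phenyl]-2-[2-(allyloxy)-5-(dimethoxymethyl)phenoxy]prop-2-enoate, via benzylic mesylate 10 (not isolated)
Conditions: MsCl, Et3N, CH2Cl2, 0 °C; then DBU, 0 °C to rt
Reagents that add atoms: none
Why: Mesylation followed by DBU-mediated E1cB elimination through the ester enolate lets both diastereomers converge on the conjugated alkene, and the isomer with the ring B aryl group trans to the ester carbonyl (Z, since the aryloxy oxygen outranks the ester carbon) should predominate as the thermodynamically favoured one, as in aldol condensation–dehydration routes to 2-aryloxycinnamates.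

Step 7
Reactants: 11 Z enol ether dimethyl acetal
Product: 12 allyl (Z)-3-[3,4-bis(allyloxy)phenyl]-2-[2-(allyloxy)-5-formylphenoxy]prop-2-enoate (ring A aldehyde)
Conditions: 1 M aq. HCl, THF, rt
Reagents that add atoms: water, O
Why: Acetal hydrolysis is fast here because the oxocarbenium ion is stabilised by the para allyloxy group, whereas the acceptor-substituted aryl enol ether, the allyl ethers and the allyl ester should be inert to dilute acid at room temperature.

Step 8
Reactants: 13 (R)-danshensu; 2 allyl bromide
Product: 14 allyl (R)-3-[3,4-bis(allyloxy)phenyl]-2-hydroxypropanoate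
Conditions: allyl bromide (3.5 equiv), K2CO3 (3.5 equiv), DMF, rt, N2
Reagents that add atoms: allyl bromide (2), C=CCBr
Why: Carbonate ionises the carboxylic acid and both phenols but not the secondary alcohol, so threefold O-alkylation leaves the hydroxyl free, and the α-proton of the hydroxy ester is far too weakly acidic for epimerisation.

Step 9
Reactants: 14 allyl (R)-3-[3,4-bis(allyloxy)phenyl]-2-hydroxypropanoate; 15 Meldrum's acid
Product: 16 3-{[(2R)-1-(allyloxy)-3-[3,4-bis(allyloxy)phenyl]-1-oxopropan-2-yl]oxy}-3-oxopropanoic acid (malonic half ester)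
Conditions: Meldrum's acid (1.3 equiv), toluene, 100 °C
Reagents that add atoms: Meldrum's acid (15), CC1(C)OC(=O)CC(=O)O1
Why: Thermal acyl transfer from Meldrum's acid (ring opening by the alcohol with loss of acetone) gives the malonic mono ester under neutral conditions, so the hindered secondary alcohol is acylated without activating agent or base and the R centre is retained.

Step 10
Reactants: 12 ring A aldehyde; 16 malonic half ester
Product: 19 heptaallyl salvianolic acid H, via iminium ion 17 (not isolated), via Mannich adduct 18 (not isolated)
Conditions: 16 (1.3 equiv), piperidine (0.2 equiv), pyridine, 50 °C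
Reagents that add atoms: none
Why: Piperidine condenses with aldehyde 12 to iminium ion 17, the enol of half ester 16 adds to it to give the β-piperidino malonic half ester 18, and loss of piperidine together with CO2 delivers the enoate and returns the amine. This is the Knoevenagel–Doebner condensation, well known for aryl aldehydes with malonic half esters, including those of aryl lactates. No ring is closed and no stereocentre is created; the only new stereo-element is the C=C, which should be E because the decarboxylative elimination passes through the conformer with aryl and ester anti and E is also the thermodynamic isomer. The aldehyde has no α-hydrogen and can only act as the electrophile, while the α-aryloxy-β-aryl acrylate already present is a poor Michael acceptor for the amine. The R centre arrives inside 16, so no hindered alcohol has to be acylated at this stage, and pyridine with catalytic piperidine at 50 °C should not epimerise it. The Z enol ether has no pathway for isomerisation under these conditions.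

Step 11
Reactants: 19 heptaallyl salvianolic acid H
Product: 20 salvianolic acid H
Conditions: Pd(PPh3)4 (10 mol%), morpholine (20 equiv), degassed THF, rt; dilute HCl work-up
Reagents that add atoms: none
Why: Zerovalent palladium ionises each allyl ester and aryl allyl ether to a π-allyl complex that morpholine captures irreversibly (Tsuji–Trost allyl transfer), so all seven allyl groups should leave under near-neutral conditions that spare both alkenes, the ester link and the stereocentre.

**Compound list**

1 | 3,4-dihydroxybenzaldehyde | O=Cc1ccc(O)c(O)c1 | starting material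
2 | allyl bromide | C=CCBr | starting material
3 | 4-(allyloxy)-3-hydroxybenzaldehyde | O=Cc1ccc(OCC=C)c(O)c1 | intermediate
4 | 3,4-bis(allyloxy)benzaldehyde | O=Cc1ccc(OCC=C)c(OCC=C)c1 | intermediate
5 | 2-(allyloxy)-5-(dimethoxymethyl)phenol | COC(OC)c1ccc(OCC=C)c(O)c1 | intermediate
6 | allyl bromoacetate | C=CCOC(=O)CBr | starting material
7 | allyl 2-[2-(allyloxy)-5-(dimethoxymethyl)phenoxy]acetate | C=CCOC(=O)COc1cc(C(OC)OC)ccc1OCC=C | intermediate
8 | lithium enolate of 7 (not isolated) | [Li]OC(OCC=C)=COc1cc(C(OC)OC)ccc1OCC=C | intermediate
9 | allyl 3-[3,4-bis(allyloxy)phenyl]-2-[2-(allyloxy)-5-(dimethoxymethyl)phenoxy]-3-hydroxypropanoate (racemic, both diastereomers) | C=CCOC(=O)C(Oc1cc(C(OC)OC)ccc1OCC=C)C(O)c1ccc(OCC=C)c(OCC=C)c1 | intermediate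
10 | benzylic mesylate of 9 (not isolated) | C=CCOC(=O)C(Oc1cc(C(OC)OC)ccc1OCC=C)C(OS(C)(=O)=O)c1ccc(OCC=C)c(OCC=C)c1 | intermediate
11 | allyl (Z)-3-[3,4-bis(allyloxy)phenyl]-2-[2-(allyloxy)-5-(dimethoxymethyl)phenoxy]prop-2-enoate | COC(OC)c1ccc(OCC=C)c(O/C(=C\c2ccc(OCC=C)c(OCC=C)c2)C(=O)OCC=C)c1 | intermediate
12 | allyl (Z)-3-[3,4-bis(allyloxy)phenyl]-2-[2-(allyloxy)-5-formylphenoxy]prop-2-enoate | O=Cc1ccc(OCC=C)c(O/C(=C\c2ccc(OCC=C)c(OCC=C)c2)C(=O)OCC=C)c1 | intermediate
13 | (R)-danshensu, (2R)-3-(3,4-dihydroxyphenyl)-2-hydroxypropanoic acid | O[C@H](Cc1ccc(O)c(O)c1)C(=O)O | starting material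
14 | allyl (R)-3-[3,4-bis(allyloxy)phenyl]-2-hydroxypropanoate | O[C@H](Cc1ccc(OCC=C)c(OCC=C)c1)C(=O)OCC=C | intermediate
15 | Meldrum's acid | CC1(C)OC(=O)CC(=O)O1 | starting material
16 | 3-{[(2R)-1-(allyloxy)-3-[3,4-bis(allyloxy)phenyl]-1-oxopropan-2-yl]oxy}-3-oxopropanoic acid | OC(=O)CC(=O)O[C@H](Cc1ccc(OCC=C)c(OCC=C)c1)C(=O)OCC=C | intermediate
17 | iminium ion from 12 and piperidine (cation, counter-ion the carboxylate of 16; not isolated) | C1CCCC[N+]1=Cc1ccc(OCC=C)c(O/C(=C\c2ccc(OCC=C)c(OCC=C)c2)C(=O)OCC=C)c1 | intermediate
18 | β-piperidino malonic half ester (Mannich adduct, diastereomer mixture at the two new centres; not isolated) | OC(=O)C(C(N1CCCCC1)c1ccc(OCC=C)c(O/C(=C\c2ccc(OCC=C)c(OCC=C)c2)C(=O)OCC=C)c1)C(=O)O[C@H](Cc1ccc(OCC=C)c(OCC=C)c1)C(=O)OCC=C | intermediate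
19 | heptaallyl salvianolic acid H (five phenols as allyl ethers, both carboxyl groups as allyl esters; E caffeoyl alkene, Z enol ether, R) | O=C(/C=C/c1ccc(OCC=C)c(O/C(=C\c2ccc(OCC=C)c(OCC=C)c2)C(=O)OCC=C)c1)O[C@H](Cc1ccc(OCC=C)c(OCC=C)c1)C(=O)OCC=C | intermediate
20 | salvianolic acid H | O=C(/C=C/c1ccc(O)c(O/C(=C\c2ccc(O)c(O)c2)C(=O)O)c1)O[C@H](Cc1ccc(O)c(O)c1)C(=O)O | target

**Count and risks**

Total steps: 11. Longest linear sequence: 8 steps (steps 1, 3, 4, 5, 6, 7, 10, 11, from 3,4-dihydroxybenzaldehyde).

Steps most likely to fail:

1. Step 10. Iminium formation and addition may be slow with the electron-rich, ortho-oxygenated aldehyde, so that the half ester decarboxylates to the acetate before it condenses, and long heating in amine could begin to epimerise the lactate centre. Fallback (same bond, other activating group): setting out from 14, Steglich esterification with diethylphosphonoacetic acid (DCC, cat. DMAP, CH2Cl2, 0 °C to rt) should give allyl (R)-3-[3,4-bis(allyloxy)phenyl]-2-[2-(diethoxyphosphoryl)acetoxy]propanoate F1. Horner–Wadsworth–Emmons olefination of aldehyde 12 with F1 under Masamune–Roush conditions (LiCl, DBU, MeCN, rt) should then form the E alkene and come back to the route at 19.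

2. Step 5. The lithium enolate of the allyl α-aryloxyacetate may rearrange (ester-enolate Claisen) or self-condense before it adds, and the aldolate may revert on warming. Fallback: setting out from 5, diazo transfer onto purchased allyl diethylphosphonoacetate (4-acetamidobenzenesulfonyl azide, DBU, MeCN, 0 °C) gives allyl 2-diazo-2-(diethoxyphosphoryl)acetate F2. Rh2(OAc)4-catalysed O–H insertion of its carbenoid into phenol 5 (toluene, 80 °C) gives allyl 2-[2-(allyloxy)-5-(dimethoxymethyl)phenoxy]-2-(diethoxyphosphoryl)acetate F3. Horner–Wadsworth–Emmons olefination of aldehyde 4 with F3 (NaH, THF, 0 °C to rt) forms the enol ether C=C directly and comes back at 11, so steps 4 to 6 are no longer needed. The geometry would still rest on the thermodynamic preference for Z.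

3. Step 11. Cleavage of seven allyl groups on one molecule may stall at partly protected stages, allyl transfer onto the electron-rich catechol carbons may compete, and the fully unmasked polyphenol may oxidise during a long reaction. Fallback (unmasking before the union): setting out from 12 and 16, each fragment is deallylated separately with Pd(PPh3)4 and morpholine in THF with acidic work-up. Aldehyde 12 gives (Z)-3-(3,4-dihydroxyphenyl)-2-(5-formyl-2-hydroxyphenoxy)prop-2-enoic acid F4, and half ester 16 gives (R)-2-[(carboxyacetyl)oxy]-3-(3,4-dihydroxyphenyl)propanoic acid F5. A protecting-group-free Knoevenagel–Doebner condensation of F4 with F5 (piperidine, pyridine, 50 °C, argon), of the kind long used for unprotected hydroxybenzaldehydes, then comes back to the route at 20.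

Further compounds
F1 | step 10 | allyl (R)-3-[3,4-bis(allyloxy)phenyl]-2-[2-(diethoxyphosphoryl)acetoxy]propanoate | CCOP(=O)(OCC)CC(=O)O[C@H](Cc1ccc(OCC=C)c(OCC=C)c1)C(=O)OCC=C
F2 | step 5 | allyl 2-diazo-2-(diethoxyphosphoryl)acetate | C=CCOC(=O)C(=[N+]=[N-])P(=O)(OCC)OCC
F3 | step 5 | allyl 2-[2-(allyloxy)-5-(dimethoxymethyl)phenoxy]-2-(diethoxyphosphoryl)acetate | C=CCOC(=O)C(Oc1cc(C(OC)OC)ccc1OCC=C)P(=O)(OCC)OCC
F4 | step 11 | (Z)-3-(3,4-dihydroxyphenyl)-2-(5-formyl-2-hydroxyphenoxy)prop-2-enoic acid | O=Cc1ccc(O)c(O/C(=C\c2ccc(O)c(O)c2)C(=O)O)c1
F5 | step 11 | (R)-2-[(carboxyacetyl)oxy]-3-(3,4-dihydroxyphenyl)propanoic acid | OC(=O)CC(=O)O[C@H](Cc1ccc(O)c(O)c1)C(=O)O
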